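## Structural features

The target 14 is a cis-fused 3,7-dioxabicyclo[3.3.0]octane: two oxolane rings, ring A (C1–C5–C6–O7–C8) and ring B (C1–C2–O3–C4–C5), share the C1–C5 bond, and a 3,4-dimethoxyphenyl group (Ar) sits on each of C2 and C6. The four stereocentres C2, C1, C5 and C6 are contiguous, (1S,2S,5R,6S). C1 is a fully substituted bridgehead with a tertiary hydroxyl, C5 is the bridgehead CH, the C6 aryl is exo (trans to C4 across ring A) and the C2 aryl is endo (trans to the C1 hydroxyl, on the concave face). Both benzylic ether carbons carry electron-rich veratryl rings, so C2–O3 and C6–O7 ionise easily and acid can equilibrate the benzylic centres; the endo aryl at C2 is most at risk. The real difficulty is the C1–C2 pair: a tertiary carbinol next to an endo benzylic ether must be set relative to C5 and C6 without passing through a free veratryl cation. All 22 carbons of 14 are present in the linear ether C6(Ar)(vinyl)–O7–C8–C1≡C2–Ar, in which the C5=C4 vinyl group and the C1≡C2 alkyne stand in a 1,6-relationship. The key step uses this feature: it joins C1 to C5 (ring A), marks C4 with boron and leaves C1=C2 as a Z-arylidene, whose geometry and faces are then turned into the C1 and C2 configurations.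

## Logic of the disconnections

14 ⇒ 13. The C2–O3 bond is cut. Its formation closes ring B, sets C2 and, by breaking the C2–O bond of an epoxide, releases the C1 hydroxyl, so one cut removes a ring, a stereocentre and the tertiary alcohol. The forward step must be an intramolecular anti opening at benzylic C2 by the C4 hydroxyl (inversion, 5-endo) under acid mild enough that no free veratryl cation forms. 13 is generated from 12 and consumed in the same flask.

13 ⇒ 12 ⇒ 11. The silyl group is put back on the C4 oxygen and the epoxide oxygen is removed (C1–O and C2–O). Both oxygens on C1 and C2 then come from one stereospecific oxygen transfer to a Z alkene, and two stereocentres reduce to an alkene geometry plus a facial choice. The forward epoxidation must attack the face anti to the C4 arm under neutral, anhydrous conditions. The silyl ether stops the hydroxyl from steering the oxidant to the syn face and from opening the epoxide prematurely.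

11 ⇒ 10 ⇒ 9. The O–Si bond is cut, then the C4–O bond is traced back to C4–B. Boron is the form in which the key step delivers C4. Its oxidation is stereochemically neutral at a primary carbon and needs only conditions that do not isomerise the arylidene.

9 ⇒ 8. The C1–C5 and C4–B bonds are cut and the hydrogen on C2 is removed, which opens ring A and restores alkene and alkyne. This is the main simplification: a ring, the C5 stereocentre and the defined alkene geometry disappear, leaving an acyclic ether with one stereocentre. The forward step must add H and C5 syn across the alkyne, close 5-exo with C4 trans to the C6 aryl, and trap C4 with boron before β-hydride elimination.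

8 ⇒ 6 + 7. The C2–aryl bond is cut. An sp–sp2 coupling brings in the second aryl ring late and convergently and avoids an electron-rich 3-arylpropargyl halide as alkylating agent. It needs only a terminal alkyne and a mild amine base, which the allylic benzylic ether tolerates.

6 ⇒ 4 + 5. The O7–C8 bond is cut. O-Alkylation of the alkoxide of 4 breaks no bond to C6, so the configuration is carried over. The base must form the alkoxide without deprotonating the propargylic position.

4 ⇒ 3 ⇒ 1 + 2. The single enantiomer is traced back to the racemate, and the C5–C6 bond is then cut. Racemic addition followed by enzymatic resolution is preferred to a direct asymmetric vinylation because C6, from which all other centres are relayed, is fixed with a margin that can be tightened through conversion. The price is half of the material and the need to keep 3 and 4 away from acid.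

## Other disconnections considered

Alternative 1: The cut is at the two C–O bonds on C1 and C2 of a ring A lactone in which C8 is still a carbonyl. The precursor is the E-veratrylidene lactone A2 (aryl cis to C5); the forward key step is OsO4/NMO syn-dihydroxylation of C1=C2 on the face away from the C5 arm, giving the diol lactone A1.
- In favour: syn-dihydroxylation is stereospecific and dependable, and the E geometry is the thermodynamic one for an α-arylidene lactone. C2 receives its oxygen directly and is never substituted afterwards, because ring B would be closed by the C2 hydroxyl attacking an activated C4 with retention at C2. On this point (no inversion at a cation-prone veratryl carbon) the alternative is better than the chosen plan.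
- Against: the key step builds neither a C–C bond nor a ring, so the enantiopure trans-disubstituted lactone must be assembled first. The trisubstituted, electron-poor enoate is a slow substrate for OsO4. C8 is one oxidation level too high, so a lactone-to-ether reduction (lactol, then silane and Lewis acid) must be run late beside a tertiary alcohol and two acid-labile benzylic ethers.
- Comparison: facial control is equal, since both plans rely on the C5 arm. Mechanistically A1 is the safer way to C2. In step economy the chosen plan should be ahead, because its key step makes ring A, C5 and the C4 handle together and keeps C8 at the right oxidation level.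

Alternative 2: The cut is the C1–C2 bond. The precursor is the α-diazo lactone A4 with a veratryl ether on C4. Rh2(OAc)4 would generate the carbenoid at C1, and 1,5-insertion into the benzylic C2–H bond would give the cis-fused furofuranone A3.
- In favour: a C–C bond and ring B form together, and the insertion is concerted and stereoretentive. Its usual preference for the cis-fused product with the aryl on the concave face is the 2-endo arrangement needed here. C2 is set without any ionisable intermediate, which is better than the epoxide opening of the chosen plan. In bonds made at the key step the two plans are equal (one C–C bond and one ring each).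
- Against: A3 has hydrogen on C1, so the bridgehead hydroxyl must be added afterwards by enolate oxidation. C8 is again a carbonyl to be reduced to CH2 next to the new tertiary alcohol. Diazo transfer to a simple lactone needs prior activation. The electron-rich arene and the ether oxygen offer the carbenoid competing paths (aromatic cycloaddition, oxonium ylide).
- Comparison: A3 is closer to 14 than 9 in skeleton (both rings closed) but further in oxidation pattern (wrong level at C8, none at C1). The step count after the key step is about equal. The count before it is longer, because ring A with its C5/C6 relationship must exist beforehand, whereas the chosen plan creates C5 in the key step.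

Alternative 3: Two C–C bonds are cut, C4–C5 and C1–C2. The arylketene A7, generated in situ, would add across the C1=C5 silyl enol ether A6 to give the endo-aryl silyloxy cyclobutanone A5. Baeyer–Villiger migration of benzylic C2 would then insert O3 and give the ring B lactone, whose C4 carbonyl must be reduced.
- In favour: it is the most convergent of the four plans. The regiochemistry (ketene carbonyl carbon to nucleophilic C5) is unambiguous, the large ketene substituent is expected on the concave face, and the C1 oxygen is present from the start. In convergence and in installing the C1–O bond it is better than the chosen plan.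
- Against: monoaryl ketenes dimerise and are sluggish partners for silyl enol ethers. A5 is a β-silyloxy cyclobutanone and prone to retro-aldol ring opening. A6 requires regioselective enolisation toward C5 rather than C8. The Baeyer–Villiger step must choose C2 over C5 and spare two veratryl rings. A lactone-to-ether reduction is again needed.
- Comparison: on paper the step count is equal to or slightly lower than that of the chosen plan, but several steps lack close precedent on this substrate class, whereas each reaction type of the chosen plan is established. Stereochemically both relay everything from C6.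

Key step: step 5

Remark 1: Ar = 3,4-dimethoxyphenyl; the locants C1–C8 of 14 are used for the same atoms in every intermediate.
Remark 2 (check of configurations): (S) at C6 in 4, 6 and 8 and (2S,3S,4Z) in 9 correspond to (1S,2S,5R,6S)-14, so the structures of 8 and 9 need no correction. The oxolane C3 descriptor changes from S in 9 to R in 10 and 11 only because CH2O outranks the alkene carbon while CH2B does not.
Remark 3 (design changes): enantiopure 4 is secured by resolution, and the alkyne aryl group is attached after etherification, so no 3-arylpropargyl bromide is needed.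

## Route

Step 1
Reactants: 1 veratraldehyde (3,4-dimethoxybenzaldehyde); 2 vinylmagnesium bromide
Product: 3 rac-1-(3,4-dimethoxyphenyl)prop-2-en-1-ol
Conditions: CH2=CHMgBr (1.2 equiv), THF, −78 → 0 °C; aq. NH4Cl
Reagents that add atoms: none
Why: Grignard 1,2-addition to a non-enolisable aryl aldehyde; the carbinol C6 is formed racemic and is kept away from acid because the benzylic allylic alcohol ionises easily.

Step 2
Reactants: 3 rac-1-(3,4-dimethoxyphenyl)prop-2-en-1-ol
Product: 4 (S)-1-(3,4-dimethoxyphenyl)prop-2-en-1-ol
Conditions: immobilised Candida antarctica lipase B, vinyl acetate, MTBE, 30 °C, stopped just past half conversion; chromatography on Et3N-deactivated silica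
Reagents that add atoms: none
Why: Lipase-catalysed kinetic resolution by enantioselective transesterification; with aryl as the large and vinyl as the medium group the enzyme should acylate the (R)-alcohol, so the (S)-alcohol remains and the C6 configuration is fixed here. Running slightly beyond half conversion raises the enantiopurity of the recovered alcohol.

Step 3
Reactants: 4 (S)-1-(3,4-dimethoxyphenyl)prop-2-en-1-ol; 5 propargyl bromide (3-bromoprop-1-yne)
Product: 6 1,2-dimethoxy-4-[(1S)-1-(prop-2-yn-1-yloxy)prop-2-en-1-yl]benzene
Conditions: NaH, THF, 0 °C; then 5, Bu4NI (cat.), 0 °C → rt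
Reagents that add atoms: none
Why: Williamson ether synthesis forming O7–C8; no bond to C6 is broken, so the configuration is retained, and NaH cannot deprotonate the propargylic CH2, which excludes a Wittig rearrangement.

Step 4
Reactants: 6 1,2-dimethoxy-4-[(1S)-1-(prop-2-yn-1-yloxy)prop-2-en-1-yl]benzene; 7 4-iodo-1,2-dimethoxybenzene
Product: 8 4-[(1S)-1-{[3-(3,4-dimethoxyphenyl)prop-2-yn-1-yl]oxy}prop-2-en-1-yl]-1,2-dimethoxybenzene
Conditions: PdCl2(PPh3)2 (2 mol %), CuI (4 mol %), Et3N/THF, rt, degassed
Reagents that add atoms: none
Why: Sonogashira coupling of a terminal alkyne with an aryl iodide at room temperature forms the C2–aryl bond; zerovalent palladium does not ionise an allyl alkyl ether under these conditions and no hydride source is present, so the 1,6-enyne is left intact.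

Step 5
Reactants: 8 4-[(1S)-1-{[3-(3,4-dimethoxyphenyl)prop-2-yn-1-yl]oxy}prop-2-en-1-yl]-1,2-dimethoxybenzene
Product: 9 2-{[(2S,3S,4Z)-2-(3,4-dimethoxyphenyl)-4-[(3,4-dimethoxyphenyl)methylidene]oxolan-3-yl]methyl}-4,4,5,5-tetramethyl-1,3,2-dioxaborolane
Conditions: Pd(OAc)2 (5 mol %), B2pin2 (1.2 equiv), MeOH (1 equiv), toluene, 50 °C
Reagents that add atoms: bis(pinacolato)diboron, CC1(C)OB(OC1(C)C)B1OC(C)(C)C(C)(C)O1
Why: Pd(OAc)2 is turned by B2pin2 and MeOH into a palladium hydride that adds syn across C1≡C2 of 8, hydrogen to C2 and palladium to C1; the addition is reversible and only this regioisomer can cyclise. The vinyl group then inserts into the C1–Pd bond in a 5-exo-trig carbopalladation that forms C1–C5 and closes ring A. The primary C4–Pd species is intercepted by transmetalation with B2pin2 and C–B reductive elimination, which must outrun β-hydride loss from C5. The closest known reaction type is the Pd(OAc)2-catalysed borylative cyclisation of 1,6-enynes with B2pin2, which covers oxygen-tethered substrates with internal alkynes. C5 is the only new stereocentre and is set by C6: in the envelope-like insertion transition state the C6 aryl takes the pseudo-equatorial position, so C4 ends trans to it (2S,3S in 9). The Z geometry of C1=C2 follows from syn hydropalladation and insertion with retention at C1, placing the aryl cis to C8 and the hydrogen cis to C5. The step needs regioselective hydropalladation, trans-2,3 induction and fast boryl capture; the substrate secures these by having its stereocentre on the allylic carbon of the reacting alkene, by offering a single cyclisation mode and by carrying no acidic or protic group that could quench the alkylpalladium.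

Step 6
Reactants: 9 2-{[(2S,3S,4Z)-2-(3,4-dimethoxyphenyl)-4-[(3,4-dimethoxyphenyl)methylidene]oxolan-3-yl]methyl}-4,4,5,5-tetramethyl-1,3,2-dioxaborolane
Product: 10 [(2S,3R,4Z)-2-(3,4-dimethoxyphenyl)-4-[(3,4-dimethoxyphenyl)methylidene]oxolan-3-yl]methanol
Conditions: NaBO3·4H2O, THF/H2O (1:1), rt
Reagents that add atoms: sodium perborate, [Na+].[O-]OB=O
Why: Oxidation of a primary alkylboronate by boron-to-oxygen 1,2-migration in the peroxoborate adduct; the mild pH of NaBO3 leaves the Z-arylidene and the benzylic ether untouched, and no stereocentre is involved.

Step 7
Reactants: 10 [(2S,3R,4Z)-2-(3,4-dimethoxyphenyl)-4-[(3,4-dimethoxyphenyl)methylidene]oxolan-3-yl]methanol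
Product: 11 tert-butyl{[(2S,3R,4Z)-2-(3,4-dimethoxyphenyl)-4-[(3,4-dimethoxyphenyl)methylidene]oxolan-3-yl]methoxy}dimethylsilane
Conditions: TBSCl, imidazole, CH2Cl2, 0 °C → rt
Reagents that add atoms: tert-butyldimethylsilyl chloride, CC(C)(C)[Si](C)(C)Cl
Why: Standard silylation of a primary alcohol; the silyl ether removes hydroxyl direction toward the syn face, adds bulk on that face and prevents premature capture of the epoxide in step 8.

Step 8
Reactants: 11 tert-butyl{[(2S,3R,4Z)-2-(3,4-dimethoxyphenyl)-4-[(3,4-dimethoxyphenyl)methylidene]oxolan-3-yl]methoxy}dimethylsilane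
Product: 12 tert-butyl{[(2R,3S,6S,7R)-2,6-bis(3,4-dimethoxyphenyl)-1,5-dioxaspiro[2.4]heptan-7-yl]methoxy}dimethylsilane
Conditions: dimethyldioxirane (acetone solution, 1.2 equiv), CH2Cl2, −40 → −20 °C; volatiles removed cold, crude used at once
Reagents that add atoms: dimethyldioxirane, CC1(C)OO1
Why: Concerted, stereospecific oxygen transfer from the dioxirane keeps the Z relationship in the epoxide; attack anti to the C5 silyloxymethyl arm, which flanks C1, sets C1 (S) and C2 (R) with the oxygen cis to H5. The neutral, anhydrous reagent leaves only acetone, which matters because the veratryl-substituted epoxide would not survive the carboxylic acid formed from a peracid.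

Step 9
Reactants: 12 tert-butyl{[(2R,3S,6S,7R)-2,6-bis(3,4-dimethoxyphenyl)-1,5-dioxaspiro[2.4]heptan-7-yl]methoxy}dimethylsilane
Product: 14 (1S,2S,5R,6S)-2,6-bis(3,4-dimethoxyphenyl)-3,7-dioxabicyclo[3.3.0]octan-1-ol, via spiro-epoxy alcohol 13 (not isolated)
Conditions: Bu4NF (1.1 equiv), THF, 0 °C; then PPTS (1.5 equiv), 0 °C → rt, same flask
Reagents that add atoms: none
Why: Fluoride desilylation gives 13; on mild protonation the C4 hydroxyl, which lies on the ring A face opposite to the epoxide oxygen, attacks benzylic C2 anti to the breaking C2–O bond (acid-catalysed 5-endo-tet epoxide opening, favoured over 4-exo attack at C1 by benzylic activation and ring strain). Inversion at C2 gives the endo aryl (2S), the epoxide oxygen becomes the C1 hydroxyl and the tether enforces the cis ring fusion.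

## Compound list

1 | veratraldehyde (3,4-dimethoxybenzaldehyde) | COc1ccc(C=O)cc1OC | starting material
2 | vinylmagnesium bromide | C=C[Mg]Br | starting material
3 | rac-1-(3,4-dimethoxyphenyl)prop-2-en-1-ol | COc1ccc(C(O)C=C)cc1OC | intermediate
4 | (S)-1-(3,4-dimethoxyphenyl)prop-2-en-1-ol | COc1ccc([C@H](C=C)O)cc1OC | intermediate
5 | propargyl bromide (3-bromoprop-1-yne) | BrCC#C | starting material
6 | 1,2-dimethoxy-4-[(1S)-1-(prop-2-yn-1-yloxy)prop-2-en-1-yl]benzene | COc1ccc([C@H](C=C)OCC#C)cc1OC | intermediate
7 | 4-iodo-1,2-dimethoxybenzene | COc1ccc(I)cc1OC | starting material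
8 | 4-[(1S)-1-{[3-(3,4-dimethoxyphenyl)prop-2-yn-1-yl]oxy}prop-2-en-1-yl]-1,2-dimethoxybenzene | COc1ccc([C@H](C=C)OCC#Cc2ccc(OC)c(OC)c2)cc1OC | intermediate
9 | 2-{[(2S,3S,4Z)-2-(3,4-dimethoxyphenyl)-4-[(3,4-dimethoxyphenyl)methylidene]oxolan-3-yl]methyl}-4,4,5,5-tetramethyl-1,3,2-dioxaborolane | COc1ccc([C@H]2OC/C(=C\c3ccc(OC)c(OC)c3)[C@@H]2CB2OC(C)(C)C(C)(C)O2)cc1OC | intermediate
10 | [(2S,3R,4Z)-2-(3,4-dimethoxyphenyl)-4-[(3,4-dimethoxyphenyl)methylidene]oxolan-3-yl]methanol | COc1ccc([C@H]2OC/C(=C\c3ccc(OC)c(OC)c3)[C@@H]2CO)cc1OC | intermediate
11 | tert-butyl{[(2S,3R,4Z)-2-(3,4-dimethoxyphenyl)-4-[(3,4-dimethoxyphenyl)methylidene]oxolan-3-yl]methoxy}dimethylsilane | COc1ccc([C@H]2OC/C(=C\c3ccc(OC)c(OC)c3)[C@@H]2CO[Si](C)(C)C(C)(C)C)cc1OC | intermediate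
12 | tert-butyl{[(2R,3S,6S,7R)-2,6-bis(3,4-dimethoxyphenyl)-1,5-dioxaspiro[2.4]heptan-7-yl]methoxy}dimethylsilane | COc1ccc([C@H]2OC[C@@]3(O[C@@H]3c4ccc(OC)c(OC)c4)[C@@H]2CO[Si](C)(C)C(C)(C)C)cc1OC | intermediate
13 | [(2R,3S,6S,7R)-2,6-bis(3,4-dimethoxyphenyl)-1,5-dioxaspiro[2.4]heptan-7-yl]methanol (not isolated) | COc1ccc([C@H]2OC[C@@]3(O[C@@H]3c4ccc(OC)c(OC)c4)[C@@H]2CO)cc1OC | intermediate
14 | (1S,2S,5R,6S)-2,6-bis(3,4-dimethoxyphenyl)-3,7-dioxabicyclo[3.3.0]octan-1-ol | COc1ccc([C@H]2OC[C@@]3(O)[C@@H]2CO[C@H]3c2ccc(OC)c(OC)c2)cc1OC | target

## Step count and least certain steps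

Total number of steps: 9. Longest linear sequence: 9 steps (1 → 3 → 4 → 6 → 8 → 9 → 10 → 11 → 12 → 14); 2, 5 and 7 are commercial and enter directly.

Step 5 (key step).
- What may go wrong: β-hydride elimination from the C4 alkylpalladium may compete with boryl transfer, which would give dienes and erase C5. Trans induction from C6 may be incomplete. Palladium may assist ionisation of the doubly activated C6–O7 bond.
- Why: boryl capture is bimolecular while elimination is intramolecular, and the veratryl allylic ether is a latent leaving group.
- Fallback (radical ring closure with the C4 oxygen in place beforehand, no boron), setting out from 6 and returning at 14: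
  - 6 is epoxidised at the vinyl group with mCPBA (the terminal alkyne is inert) to the oxirane F1. Both epimers at C5 are acceptable because C5 becomes a radical.
  - Sonogashira coupling with 7 gives the aryl alkyne oxirane F2.
  - Cp2TiCl (trivalent titanium, made from Cp2TiCl2 and Zn in THF) opens the oxirane homolytically to the secondary C5 radical, which closes ring A by 5-exo-dig attack on C1, trans to the C6 aryl.
  - The α-aryl vinyl radical should be quenched from the side away from C5, giving the E-arylidene alcohol F3 (aryl cis to C5). Any Z isomer formed is 10 and rejoins the route there.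
  - Because the geometry of F3 is the reverse of that of 10, the two oxygens are added syn rather than anti. OsO4/NMO on the face anti to the C4 arm gives the triol F4.
  - Selective sulfonylation of the primary hydroxyl (TsCl, pyridine, 0 °C) gives the primary tosylate F5. K2CO3 in MeOH then lets the C2 hydroxyl displace the tosylate at C4 with retention at C2, which closes ring B and gives 14.

Step 9.
- What may go wrong: loss of stereospecificity at C2. The veratryl group may let the protonated epoxide ionise to a benzylic cation before the C4 hydroxyl arrives, and rotation about C1–C2 or later acid-mediated equilibration would then give the exo-aryl epimer.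
- Fallback (base-mediated SN2 on a cyclic sulfate instead of acid-mediated epoxide opening), setting out from 11 and returning at 14:
  - OsO4 (cat.)/NMO dihydroxylates 11 syn on the face anti to the silyloxymethyl arm, giving the diol F6.
  - SOCl2/Et3N, then RuCl3 (cat.)/NaIO4 with short contact at 0 °C, give the cyclic sulfate F7.
  - Bu4NF unmasks the C4 alkoxide, which displaces the sulfate oxygen at C2 with inversion (the leaving oxygen lies outside the new ring). This gives the C1 hydrogen sulfate F8.
  - Brief hydrolysis (cat. H2SO4, THF/H2O, rt) frees the C1 hydroxyl and gives 14.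

Step 8.
- What may go wrong: poor facial selectivity, because the anti face is free of the adjacent C4 arm but carries the more remote C6 aryl. The veratryl epoxide may also open or rearrange on traces of acid or on silica before step 9.
- Fallback (reagent control instead of substrate control), setting out from 11 and returning at 12: Shi epoxidation with the D-fructose-derived chiral ketone and KHSO5 in a K2CO3-buffered MeCN/dimethoxymethane/H2O medium at pH about 10.5 and 0 °C. By analogy with trans-β-methylstyrene-type alkenes this ketone should deliver oxygen to the face anti to the C4 arm (matched pair), and the medium stays basic. No new compound is made.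

Step 2.
- What may go wrong: insufficient discrimination between the vinyl and aryl groups by the enzyme, leaving 4 of incomplete enantiopurity, or slow acylation of this hindered carbinol.
- Fallback (asymmetric synthesis instead of resolution), setting out from 1 and returning at 4, bypassing 3: transmetalation of 2 with ZnCl2 gives divinylzinc F9, which is added to 1 in the presence of catalytic (−)-3-exo-(dimethylamino)isoborneol. Si-face delivery gives the (S)-carbinol 4 directly.

## Further compounds

F1 | step 5 | 2-[(R)-(3,4-dimethoxyphenyl)(prop-2-yn-1-yloxy)methyl]oxirane, both oxirane epimers (C6 as in 6) | COc1ccc([C@H](C2CO2)OCC#C)cc1OC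
F2 | step 5 | 2-[(R)-(3,4-dimethoxyphenyl){[3-(3,4-dimethoxyphenyl)prop-2-yn-1-yl]oxy}methyl]oxirane, both oxirane epimers | COc1ccc([C@H](C2CO2)OCC#Cc3ccc(OC)c(OC)c3)cc1OC
F3 | step 5 | [(2S,3R,4E)-2-(3,4-dimethoxyphenyl)-4-[(3,4-dimethoxyphenyl)methylidene]oxolan-3-yl]methanol | COc1ccc([C@H]2OC/C(=C/c3ccc(OC)c(OC)c3)[C@@H]2CO)cc1OC
F4 | step 5 | (3S,4R,5S)-5-(3,4-dimethoxyphenyl)-3-[(S)-(3,4-dimethoxyphenyl)(hydroxy)methyl]-4-(hydroxymethyl)oxolan-3-ol | COc1ccc([C@H]2OC[C@@]([C@@H](O)c3ccc(OC)c(OC)c3)(O)[C@@H]2CO)cc1OC
F5 | step 5 | primary 4-methylbenzenesulfonate of F4 (tosylate on the C4 oxygen) | COc1ccc([C@H]2OC[C@@]([C@@H](O)c3ccc(OC)c(OC)c3)(O)[C@@H]2COS(=O)(=O)c4ccc(C)cc4)cc1OC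
F6 | step 9 | (3S,4R,5S)-4-{[tert-butyl(dimethyl)silyl]oxymethyl}-5-(3,4-dimethoxyphenyl)-3-[(R)-(3,4-dimethoxyphenyl)(hydroxy)methyl]oxolan-3-ol | COc1ccc([C@H]2OC[C@@]([C@H](O)c3ccc(OC)c(OC)c3)(O)[C@@H]2CO[Si](C)(C)C(C)(C)C)cc1OC
F7 | step 9 | cyclic sulfate of F6 (1,3,2-dioxathiolane 2,2-dioxide spiro-fused at C1 of ring A) | COc1ccc([C@H]2OC[C@@]3(OS(=O)(=O)O[C@@H]3c4ccc(OC)c(OC)c4)[C@@H]2CO[Si](C)(C)C(C)(C)C)cc1OC
F8 | step 9 | C1 hydrogen sulfate of 14 | COc1ccc([C@H]2OC[C@@]3(OS(=O)(=O)O)[C@@H]2CO[C@H]3c2ccc(OC)c(OC)c2)cc1OC
F0 | step 8 | none | none
F9 | step 2 | divinylzinc | C=C[Zn]C=C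
A1 | alternative 1 | C1,C2-diol lactone (ring A lactone with C8 carbonyl, silyl ether on the C4 oxygen) | COc1ccc([C@H]2OC(=O)[C@@]([C@@H](O)c3ccc(OC)c(OC)c3)(O)[C@@H]2CO[Si](C)(C)C(C)(C)C)cc1OC
A2 | alternative 1 | E-veratrylidene lactone (aryl cis to C5, silyl ether on the C4 oxygen) | COc1ccc([C@H]2OC(=O)/C(=C/c3ccc(OC)c(OC)c3)[C@@H]2CO[Si](C)(C)C(C)(C)C)cc1OC
A3 | alternative 2 | 2-endo,6-exo-diaryl-3,7-dioxabicyclo[3.3.0]octan-8-one | COc1ccc([C@H]2OC(=O)[C@H]3[C@@H]2CO[C@H]3c2ccc(OC)c(OC)c2)cc1OC
A4 | alternative 2 | C1 diazo lactone with a 3,4-dimethoxybenzyl ether on C4 | COc1ccc([C@H]2OC(=O)C(=[N+]=[N-])[C@@H]2COCc3ccc(OC)c(OC)c3)cc1OC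
A5 | alternative 3 | endo-aryl silyloxy cyclobutanone fused to ring A (3-oxabicyclo[3.2.0]heptan-6-one) | COc1ccc([C@H]2OC[C@@]3(O[Si](C)(C)C(C)(C)C)[C@@H]2C(=O)[C@H]3c2ccc(OC)c(OC)c2)cc1OC
A6 | alternative 3 | (S)-tert-butyl{[5-(3,4-dimethoxyphenyl)-2,5-dihydrofuran-3-yl]oxy}dimethylsilane (C1=C5 silyl enol ether) | COc1ccc([C@H]2OCC(O[Si](C)(C)C(C)(C)C)=C2)cc1OC
A7 | alternative 3 | (3,4-dimethoxyphenyl)ketene | COc1ccc(C=C=O)cc1OC
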